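Telling the south-east flask from the west run by its electrophile is impossible so far: at 60.0 min the south-east flask reads 59.9% and the west run 59.9%, though the west run holds twice the buffer base.

| setting | south-east | west | flask |
|---|---|---|---|
| electrophile | 0.098 M | 0.098 M | 0.098 M |
| nucleophile | 0.176 M | 0.176 M | 0.176 M |
| buffer base | 0.098 M | 0.20 M | 0.0980 M |
| buffer acid | 0.098 M | 0.098 M | 0.0980 M |
| remark | the very flask that is asked about, followed so far | run made earlier |  |
| time |  |  | 4.0 h |

south-east run (percent of the electrophile charged)

| time / min | electrophile / % | target / % |
|---|---|---|
| 20.0 | 78.7 | 11.5 |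
| 40.0 | 67.5 | 18.0 |
| 60.0 | 59.9 | 23.6 |
| 80.0 | 55.1 | 26.7 |
| 90.0 | 52.4 | 27.9 |

west run (percent of the electrophile charged)

| time / h | electrophile / % | target / % |
|---|---|---|
| 0.333 | 80.2 | 12.4 |
| 1.00 | 59.9 | 23.9 |
| 2.00 | 49.4 | 30.6 |
| 3.00 | 43.4 | 35.1 |
| 4.00 | 41.0 | 36.7 |

(standard deviation of a reading: 0.5 percentage points)

- acid is the free proton; pH is minus the decimal logarithm of its molar concentration
- a species is counted by the electrophile in it: one idle adduct counts as two
- amounts and yields of target count idle adduct too
- steps under discussion: electrophile + nucleophile -> acid + target + leaving group; protonated nucleophile <-> nucleophile + acid; buffer acid <-> buffer base + acid; electrophile + target <-> idle adduct; electrophile -> decomposition product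
- the earlier runs do not show the pH; that part of a forecast is a guess
- in an amount of target, one idle adduct counts as one target
- what has gone from electrophile into another species counts as reacted, even if it can come back

1. part of the electrophile that has reacted at 4.0 h
2. pH of the solution at 4.0 h

For the quick number, the south-east flask can borrow from the west run, which shows 41.0% electrophile left at 4.00 h, so about 59.0% reacted. The count behind this borrowing is my own. Each buffer acid ties up one nucleophile, and each target then costs two nucleophiles, one used in the step and one taking the acid released. Per electrophile charged:

(1.80 − 1.00) / 2 = 39.8%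

This target mark, the part of the electrophile charged that has become target when the count leaves no free nucleophile, contains no buffer base. The west run's 36.7% target stands below it. The remaining gap places the pH relative to the nucleophile's pKa, so the pH itself stays a guess:

log10(free / protonated nucleophile) = −1.34

The forecast gives 58% reacted and pH 7, the latter “about 1.3 units below the nucleophile's pKa”. Its reacted part is a little less than the borrowed figure.

The south-east flask gives 59.2% reacted and pH 7.25, with 36.9% target at 4.00 h, below the mark of 39.8%. The forecast stands within its margins.

    electrophile + nucleophile → acid + target + leaving group (k = 6.12 M⁻¹ h⁻¹)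
    protonated nucleophile ⇌ nucleophile + acid, settled at all times (K = 2.50 × 10⁻⁹ M)
    buffer acid ⇌ buffer base + acid, settled at all times (K = 5.00 × 10⁻⁵ M)
    electrophile + target ⇌ idle adduct, settled at all times (K = 38.0 M⁻¹)
    electrophile → decomposition product (k = 4.94 × 10⁻⁴ h⁻¹)

The neighbour flask, with the same charges but 0.17 M of buffer acid, gets the same count:

(1.80 − 1.73) / 2 = 3.06%

That neighbour flask holds 4.38% target at 4.00 h, past its mark. Its nucleophile, the limiting reagent, is down to 0.39% of its charge, and 7.95% of its electrophile has reacted.

All runs stem from a simulated flask from invented constants; scatter was added.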